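**Retrosynthetic overview**

1. Feature: the cis-fused hexahydroisobenzofuran, i.e. the tetrahydrofuran O–C2–C1–C10–C9 fused at C1–C10 to the cyclohexane C1–C10–C11–C12–C13–C14, with four contiguous stereocentres (C2, C1, C10, C9) around the ring oxygen; with a formyl group imagined on C10 it is a 3-acyltetrahydrofuran. Further numbering: oxonane O–C2–C3–C4–C5–C6–C7–C8–C9 with the C19 methylene on C7; oxepane C3–O–C16–C15–C14–C1–C2; methyls C17 on C15, C18 on C3, C20 on C11.
2. Key disconnection (C1–C2 and C9–C10 in one operation): Lewis-acid ionization of a dienyl dioxolane, Prins attack of the carvone-derived diene on the oxocarbenium ion and pinacol shift of C9 to C10 give the tetrahydrofuran with a C10 formyl group, which is later excised photochemically.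
3. The dioxolane comes from (R)-carvone (C1, C10–C17, C20; as its dienyl triflate), (R)-glycidol plus (triisopropylsilyl)acetylene (C9, C8, C7, C19; joined to the triflate by a Ni/Cr-mediated coupling) and propane-1,3-diol (C4–C6; extended to the (Z)-enal that brings C2, C3, C18).
4. After the key step: C3 tertiary alcohol by hydroxyl-directed epoxidation of the (Z)-C3=C4 alkene and hydride opening; C15/C16 by hydroboration of the isopropenyl group; oxepane by C16–O etherification; C11/C12 cis-diol by osmylation, then C12 octanoylation; oxonane by Nozaki–Hiyama–Kishi closure of C6–C7; C6 deoxygenation by palladium-catalysed formate reduction.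
5. Ring order: cyclohexene (from carvone) → tetrahydrofuran (step 14) → oxepane (step 21) → oxonane (step 27).

Key step: step 14

Remark on the chemistry: the C3=C4 alkene is carried as the Z isomer. Its geometry has no bearing on the key step, but its A(1,3) strain fixes the C2–C3 rotamer for the epoxidation that sets C3. Locants C1–C20 in all names follow the overview.

**Route**

Step 1
Reactants: 1 propane-1,3-diol
Product: 2 3-[(tert-butyldiphenylsilyl)oxy]propan-1-ol
Conditions: t-BuPh2SiCl (1 equiv), imidazole, THF, 0 °C → rt; 1 in threefold excess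
Reagents that add atoms: tert-butyl(chloro)diphenylsilane, CC(C)(C)[Si](Cl)(c1ccccc1)c1ccccc1
Why: Silylation of a symmetric diol used in excess should stop at the mono-ether (statistical monoprotection), and the bulky silyl group is chosen to survive the Lewis acid of step 14.

Step 2
Reactants: 2 3-[(tert-butyldiphenylsilyl)oxy]propan-1-ol
Product: 3 3-[(tert-butyldiphenylsilyl)oxy]propanal
Conditions: TEMPO (cat.), PhI(OAc)2, CH2Cl2, rt
Reagents that add atoms: none
Why: The nitroxyl-catalysed oxidation of a primary alcohol (TEMPO/PhI(OAc)2) stops at the aldehyde and does not touch the silyl ether.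

Step 3
Reactants: 3 3-[(tert-butyldiphenylsilyl)oxy]propanal; 4 methyl 2-[bis(2,2,2-trifluoroethoxy)phosphoryl]propanoate
Product: 6 methyl (2Z)-5-[(tert-butyldiphenylsilyl)oxy]-2-methylpent-2-enoate, via phosphonate carbanion 5 (not isolated)
Conditions: 4, KN(SiMe3)2, 18-crown-6, THF, −78 °C; then 3
Reagents that add atoms: none
Why: Still–Gennari olefination: the electron-poor bis(trifluoroethyl) phosphonate makes elimination of the first-formed adduct fast, so the kinetic Z-trisubstituted enoate should result.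

Step 4
Reactants: 6 methyl (2Z)-5-[(tert-butyldiphenylsilyl)oxy]-2-methylpent-2-enoate
Product: 7 (2Z)-5-[(tert-butyldiphenylsilyl)oxy]-2-methylpent-2-en-1-ol
Conditions: i-Bu2AlH (2.2 equiv), CH2Cl2, −78 °C; aqueous potassium sodium tartrate work-up
Reagents that add atoms: none
Why: 1,2-Reduction of the conjugated ester by the aluminium hydride leaves the alkene geometry and the silyl ether untouched.

Step 5
Reactants: 7 (2Z)-5-[(tert-butyldiphenylsilyl)oxy]-2-methylpent-2-en-1-ol
Product: 8 (2Z)-5-[(tert-butyldiphenylsilyl)oxy]-2-methylpent-2-enal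
Conditions: Dess–Martin periodinane, pyridine, CH2Cl2, 0 °C; used at once
Reagents that add atoms: none
Why: The buffered Dess–Martin oxidation is mild and non-acidic, so the Z-enal should form without isomerization to the E isomer.

Step 6
Reactants: 9 (R)-glycidol
Product: 10 triethyl{[(2S)-oxiran-2-yl]methoxy}silane
Conditions: Et3SiCl, imidazole, CH2Cl2, 0 °C
Reagents that add atoms: chlorotriethylsilane, CC[Si](Cl)(CC)CC
Why: Silylation of the primary hydroxyl leaves the epoxide and its stereocentre untouched, and the triethylsilyl group is chosen because step 9 can oxidize it off directly.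

Step 7
Reactants: 10 triethyl{[(2S)-oxiran-2-yl]methoxy}silane; 11 ethynyltri(propan-2-yl)silane
Product: 13 (2S)-1-[(triethylsilyl)oxy]-5-[tri(propan-2-yl)silyl]pent-4-yn-2-ol, via lithium acetylide 12 (not isolated)
Conditions: 11, n-BuLi, THF, −78 °C; BF3·OEt2; then 10, −78 °C
Reagents that add atoms: none
Why: The BF3-activated opening of a terminal epoxide by a lithium acetylide (Yamaguchi–Hirao alkynylation) is an SN2 attack at the unsubstituted carbon, so the glycidol stereocentre is carried over unchanged as the future C9.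

Step 8
Reactants: 13 (2S)-1-[(triethylsilyl)oxy]-5-[tri(propan-2-yl)silyl]pent-4-yn-2-ol
Product: 14 (2S)-1,2-bis[(triethylsilyl)oxy]-5-[tri(propan-2-yl)silyl]pent-4-yne
Conditions: Et3SiCl, imidazole, DMAP (cat.), CH2Cl2, rt
Reagents that add atoms: chlorotriethylsilane, CC[Si](Cl)(CC)CC
Why: Standard silylation of the secondary alcohol gives the bis-silyl ether that step 9 requires.

Step 9
Reactants: 14 (2S)-1,2-bis[(triethylsilyl)oxy]-5-[tri(propan-2-yl)silyl]pent-4-yne
Product: 16 (2S)-2-[(triethylsilyl)oxy]-5-[tri(propan-2-yl)silyl]pent-4-ynal, via alkoxysulfonium chloride 15 (not isolated)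
Conditions: (COCl)2, DMSO, CH2Cl2, −78 → −40 °C; then Et3N, −78 → 0 °C
Reagents that add atoms: none
Why: Under Swern conditions a primary triethylsilyl ether is cleaved and oxidized in one pot while a secondary one survives, and at low temperature the α-silyloxy aldehyde should not epimerize.

Step 10
Reactants: 17 (R)-carvone
Product: 19 (3R)-6-methyl-3-(prop-1-en-2-yl)cyclohexa-1,5-dien-1-yl trifluoromethanesulfonate, via lithium dienolate 18 (not isolated)
Conditions: LiN(i-Pr)2, THF, −78 °C; then PhNTf2, −78 → 0 °C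
Reagents that add atoms: N-phenylbis(trifluoromethanesulfonimide), O=S(=O)(N(c1ccccc1)S(=O)(=O)C(F)(F)F)C(F)(F)F
Why: Kinetic deprotonation of the enone at the α′ methylene gives the cross-conjugated dienolate, which is trapped on oxygen as the enol triflate; the carvone stereocentre (future C14) is not involved.

Step 11
Reactants: 19 carvone dienyl triflate; 16 (2S)-2-[(triethylsilyl)oxy]-5-[tri(propan-2-yl)silyl]pent-4-ynal
Product: 20 dienyl carbinol with C9 triethylsilyl ether (both carbinol epimers)
Conditions: CrCl2 (4 equiv), NiCl2 (2 mol %), DMF, rt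
Reagents that add atoms: none
Why: Nozaki–Hiyama–Kishi coupling of an enol triflate: zerovalent nickel inserts into the C–OTf bond, the dienyl group passes to chromium and adds to the aldehyde alone without touching the α-silyloxy centre; the new carbinol centre needs no control because it becomes the formyl carbon.

Step 12
Reactants: 20 dienyl carbinol with C9 triethylsilyl ether
Product: 21 dienyl 1,2-diol (both carbinol epimers; C9 is S)
Conditions: HF·pyridine, pyridine, THF, 0 °C
Reagents that add atoms: none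
Why: Buffered HF·pyridine removes the labile triethylsilyl ether and leaves the alkynyl C–Si bond and the acid-sensitive dienyl carbinol intact.

Step 13
Reactants: 21 dienyl 1,2-diol; 8 (2Z)-5-[(tert-butyldiphenylsilyl)oxy]-2-methylpent-2-enal
Product: 22 dienyl dioxolane (mixture at the acetal and carbinol carbons)
Conditions: pyridinium p-toluenesulfonate (cat.), MgSO4, CH2Cl2, −20 → 0 °C
Reagents that add atoms: none
Why: Acid-catalysed acetalization of the 1,2-diol with the enal under dehydrating conditions at low temperature should give the dioxolane without Z to E isomerization, and any mixture at the two non-persisting centres serves.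

Step 14
Reactants: 22 dienyl dioxolane
Product: 25 C10-formyl cis-hexahydroisobenzofuran, via oxocarbenium ion 23 (not isolated), via allyl cation 24 (not isolated)
Conditions: SnCl4 (0.25 equiv), CH2Cl2, −78 → −20 °C
Reagents that add atoms: none
Why: SnCl4 ionizes the acetal at the C–O bond of the dienylic oxygen (the other opening is unproductive and reversible), giving an oxocarbenium ion on the C9 oxygen that is conjugated with the Z-alkenyl group. C1, the terminus of the 1,3-diene, adds to C2 in a 6-endo Prins cyclization through a chair transition state with the C9 propargyl and C2 alkenyl groups equatorial, which forms C1–C2 and a tertiary allyl cation at C10 delocalized over C11–C12. C9 then shifts from the carbinol carbon to C10 with retention (pinacol rearrangement), which forms C9–C10, contracts the six-membered oxacycle to the tetrahydrofuran (the five-membered ring arises by this suprafacial 1,2-shift, not by a direct 5-ring closure) and turns the carbinol carbon into the formyl group; the closest known reaction type is the Prins cyclization–pinacol rearrangement of 4-alkenyl-1,3-dioxolanes to 3-acyltetrahydrofurans. C2 is set relative to C9 by the chair with an equatorial alkenyl group, C1 by attack of the oxocarbenium ion on the diene face anti to the C14 isopropenyl group, and C10 by migration of C9 to the face on which it is tethered, which enforces the cis ring fusion. The step needs the C9-controlled chair and the C14-controlled diene face to agree (the (R)-carvone/(R)-glycidol pairing is the matched one), attack at the diene terminus (secured by the tertiary allylic cation it produces) and a pinacol shift faster than proton loss or capture by the isopropenyl and alkyne groups (secured by the aligned C9–C bond and the tin alkoxide donor, with the bulky silyl group keeping the alkyne out). Both epimers at the carbinol and acetal carbons converge because both carbons lose their configuration.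

Step 15
Reactants: 25 C10-formyl cis-hexahydroisobenzofuran
Product: 26 cis-hexahydroisobenzofuran with H10
Conditions: hν (medium-pressure Hg lamp, Pyrex filter), degassed 1,4-dioxane, rt
Reagents that add atoms: none
Why: Norrish α-cleavage of the β,γ-unsaturated aldehyde gives a formyl/allyl radical pair that collapses by hydrogen transfer with loss of CO (photochemical decarbonylation), returning hydrogen to C10 on the face the formyl group occupied, the only one compatible with the cis ring fusion.

Step 16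
Reactants: 26 cis-hexahydroisobenzofuran with H10
Product: 27 C6 homoallylic alcohol
Conditions: HF·pyridine, pyridine, THF, rt
Reagents that add atoms: none
Why: HF·pyridine cleaves the primary silyl ether but not the alkynyl C–Si bond, which frees the hydroxyl that directs step 17.

Step 17
Reactants: 27 C6 homoallylic alcohol
Product: 28 (3S,4S)-epoxy alcohol
Conditions: VO(acac)2 (5 mol %), t-BuOOH (anhydrous, 1.5 equiv), CH2Cl2, 0 °C → rt
Reagents that add atoms: tert-butyl hydroperoxide, CC(C)(C)OO
Why: In this hydroxyl-directed epoxidation the vanadate ester of the homoallylic C6 hydroxyl delivers oxygen only to C3=C4; A(1,3) strain of the Z-alkene holds C2–H in the alkene plane, so C1 blocks one face and oxygen should arrive on the face flanked by the ring oxygen, which sets C3 as S.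

Step 18
Reactants: 28 (3S,4S)-epoxy alcohol
Product: 29 C3,C6-diol with (3S) tertiary alcohol
Conditions: LiAlH4, THF, 0 °C → rt; aqueous NaOH work-up
Reagents that add atoms: none
Why: Hydride opens the trisubstituted epoxide by SN2 attack at the secondary C4, aided by delivery from the C6 alkoxyaluminate, so the C3–O bond keeps its configuration and the C4 stereocentre disappears.

Step 19
Reactants: 29 C3,C6-diol with (3S) tertiary alcohol
Product: 30 C6 silyl ether with free C3 hydroxyl
Conditions: t-BuPh2SiCl (1.1 equiv), imidazole, CH2Cl2, 0 °C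
Reagents that add atoms: tert-butyl(chloro)diphenylsilane, CC(C)(C)[Si](Cl)(c1ccccc1)c1ccccc1
Why: The primary hydroxyl is silylated much faster than the tertiary one, which masks C6 again (it had to be free only for step 17) and keeps the C3 hydroxyl available for the etherification.

Step 20
Reactants: 30 C6 silyl ether with free C3 hydroxyl
Product: 32 (15R) C16 primary alcohol, via B-alkyl-9-BBN adduct 31 (not isolated)
Conditions: 9-BBN (3 equiv), THF, 0 °C → rt; then NaOH, H2O2, 0 °C
Reagents that add atoms: hydrogen peroxide, OO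
Why: 9-BBN adds to the 1,1-disubstituted alkene in preference to the trisubstituted alkene and the silyl-capped alkyne; with C14–H eclipsing the C15=C16 bond the borane should approach past C13H2 and not past the substituted C1, which sets C15 as R, and the C–B bond is oxidized with retention (hydroboration–oxidation).

Step 21
Reactants: 32 (15R) C16 primary alcohol
Product: 34 oxepane tricycle, via primary triflate 33 (not isolated)
Conditions: Tf2O (1.1 equiv), 2,6-lutidine, CH2Cl2, −78 °C → rt
Reagents that add atoms: none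
Why: Only the primary hydroxyl is triflated at low temperature, and the tertiary C3 hydroxyl displaces the triflate in a 7-exo-tet Williamson-type etherification that closes the oxepane without touching any stereocentre.

Step 22
Reactants: 34 oxepane tricycle
Product: 35 (11R,12S)-diol
Conditions: OsO4 (5 mol %), N-methylmorpholine N-oxide, acetone–H2O, rt
Reagents that add atoms: N-methylmorpholine N-oxide, C[N+]1([O-])CCOCC1; water, O
Why: Catalytic osmylation adds both oxygens syn to the only alkene, from the face opposite the pseudoaxial C10–C9 bond of the cis-fused tetrahydrofuran, which sets C11 as R and C12 as S.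

Step 23
Reactants: 35 (11R,12S)-diol; 36 octanoyl chloride
Product: 37 C12 octanoate
Conditions: 36 (1.2 equiv), pyridine, DMAP (cat.), CH2Cl2, 0 °C
Reagents that add atoms: none
Why: DMAP-catalysed acyl transfer occurs at the secondary C12 hydroxyl and leaves the hindered tertiary C11 hydroxyl free.

Step 24
Reactants: 37 C12 octanoate
Product: 38 C6 alcohol with terminal alkyne
Conditions: n-Bu4NF, AcOH, THF, rt
Reagents that add atoms: none
Why: Fluoride cleaves the silyl ether and the alkynyl C–Si bond in one operation, and the acetic acid buffer protects the octanoate from acyl migration or hydrolysis.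

Step 25
Reactants: 38 C6 alcohol with terminal alkyne
Product: 40 2-iodoallyl compound, via iodoalkenylborane 39 (not isolated)
Conditions: B-iodo-9-BBN (4 equiv), pentane–CH2Cl2, −20 → 0 °C; then AcOH, 0 °C; aqueous NaHCO3 work-up
Reagents that add atoms: B-iodo-9-borabicyclo[3.3.1]nonane, IB1C2CCCC1CCC2
Why: Haloboration: the B–I bond adds syn across the terminal alkyne with iodine on the internal carbon C7, and protonolysis of the alkenyl–boron bond by acetic acid gives the 2-iodoalkene; the two hydroxyls are expected to be held as borinates by the extra reagent and set free on work-up.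

Step 26
Reactants: 40 2-iodoallyl compound
Product: 41 C6 aldehyde
Conditions: Dess–Martin periodinane, pyridine, CH2Cl2, 0 °C → rt
Reagents that add atoms: none
Why: The Dess–Martin oxidation converts the primary alcohol to the aldehyde and cannot oxidize the tertiary alcohol.

Step 27
Reactants: 41 C6 aldehyde
Product: 42 tetracyclic C6 allylic alcohol
Conditions: CrCl2 (10 equiv), NiCl2 (1 mol %), DMSO, rt, high dilution (0.003 M)
Reagents that add atoms: none
Why: Intramolecular Nozaki–Hiyama–Kishi reaction: the alkenylchromium species formed from the iodide adds only to the aldehyde, tolerating the free tertiary hydroxyl and the ester, and forms C6–C7 to close the oxonane; the C6 configuration is irrelevant because the hydroxyl is removed.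

Step 28
Reactants: 42 tetracyclic C6 allylic alcohol
Product: 43 C6 methyl carbonate
Conditions: ClCO2Me, pyridine, DMAP (cat.), CH2Cl2, 0 °C
Reagents that add atoms: methyl chloroformate, COC(=O)Cl
Why: The secondary allylic hydroxyl is acylated by the chloroformate while the tertiary hydroxyl is too hindered to react.

Step 29
Reactants: 43 C6 methyl carbonate
Product: 44 CNP0286133.1 (target)
Conditions: Pd2(dba)3·CHCl3 (5 mol %), n-Bu3P (20 mol %), HCO2H, Et3N, THF, 50 °C
Reagents that add atoms: none
Why: Tsuji-type formate reduction: zerovalent palladium ionizes the carbonate to a π-allyl complex spanning C6–C7–C19, and hydride from the palladium formate is delivered to the more substituted terminus C6, which leaves the 1,1-disubstituted C7=C19 alkene of the target.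

**Compound list**

1 | propane-1,3-diol | OCCCO | starting material
2 | 3-[(tert-butyldiphenylsilyl)oxy]propan-1-ol | OCCCO[Si](c1ccccc1)(c1ccccc1)C(C)(C)C | intermediate
3 | 3-[(tert-butyldiphenylsilyl)oxy]propanal | O=CCCO[Si](c1ccccc1)(c1ccccc1)C(C)(C)C | intermediate
4 | methyl 2-[bis(2,2,2-trifluoroethoxy)phosphoryl]propanoate | COC(=O)C(C)P(=O)(OCC(F)(F)F)OCC(F)(F)F | starting material
5 | potassium carbanion of phosphonate 4 (not isolated) | COC(=O)[C-](C)P(=O)(OCC(F)(F)F)OCC(F)(F)F.[K+] | intermediate
6 | methyl (2Z)-5-[(tert-butyldiphenylsilyl)oxy]-2-methylpent-2-enoate | COC(=O)/C(C)=C\CCO[Si](c1ccccc1)(c1ccccc1)C(C)(C)C | intermediate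
7 | (2Z)-5-[(tert-butyldiphenylsilyl)oxy]-2-methylpent-2-en-1-ol | OC/C(C)=C\CCO[Si](c1ccccc1)(c1ccccc1)C(C)(C)C | intermediate
8 | (2Z)-5-[(tert-butyldiphenylsilyl)oxy]-2-methylpent-2-enal | O=C/C(C)=C\CCO[Si](c1ccccc1)(c1ccccc1)C(C)(C)C | intermediate
9 | (R)-glycidol, (2R)-oxiran-2-ylmethanol | OC[C@@H]1CO1 | starting material
10 | triethyl{[(2S)-oxiran-2-yl]methoxy}silane | CC[Si](CC)(CC)OC[C@@H]1CO1 | intermediate
11 | ethynyltri(propan-2-yl)silane, (triisopropylsilyl)acetylene | C#C[Si](C(C)C)(C(C)C)C(C)C | starting material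
12 | lithium [tri(propan-2-yl)silyl]acetylide (not isolated) | [Li]C#C[Si](C(C)C)(C(C)C)C(C)C | intermediate
13 | (2S)-1-[(triethylsilyl)oxy]-5-[tri(propan-2-yl)silyl]pent-4-yn-2-ol | CC[Si](CC)(CC)OC[C@@H](O)CC#C[Si](C(C)C)(C(C)C)C(C)C | intermediate
14 | (2S)-1,2-bis[(triethylsilyl)oxy]-5-[tri(propan-2-yl)silyl]pent-4-yne | CC[Si](CC)(CC)OC[C@@H](O[Si](CC)(CC)CC)CC#C[Si](C(C)C)(C(C)C)C(C)C | intermediate
15 | dimethyl{[(2S)-2-[(triethylsilyl)oxy]-5-[tri(propan-2-yl)silyl]pent-4-yn-1-yl]oxy}sulfonium chloride (not isolated) | C[S+](C)OC[C@@H](O[Si](CC)(CC)CC)CC#C[Si](C(C)C)(C(C)C)C(C)C.[Cl-] | intermediate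
16 | (2S)-2-[(triethylsilyl)oxy]-5-[tri(propan-2-yl)silyl]pent-4-ynal | O=C[C@@H](O[Si](CC)(CC)CC)CC#C[Si](C(C)C)(C(C)C)C(C)C | intermediate
17 | (R)-carvone | CC(=C)[C@@H]1CC=C(C)C(=O)C1 | starting material
18 | lithium (3R)-6-methyl-3-(prop-1-en-2-yl)cyclohexa-1,5-dien-1-olate (not isolated) | CC(=C)[C@@H]1CC=C(C)C(O[Li])=C1 | intermediate
19 | (3R)-6-methyl-3-(prop-1-en-2-yl)cyclohexa-1,5-dien-1-yl trifluoromethanesulfonate | CC(=C)[C@@H]1CC=C(C)C(OS(=O)(=O)C(F)(F)F)=C1 | intermediate
20 | (1RS,2S)-1-[(3R)-6-methyl-3-(prop-1-en-2-yl)cyclohexa-1,5-dien-1-yl]-2-[(triethylsilyl)oxy]-5-[tri(propan-2-yl)silyl]pent-4-yn-1-ol (both carbinol epimers; C2 of the chain is the future C9) | C=C(C)[C@@H]1CC=C(C)C(=C1)C(O)[C@@H](O[Si](CC)(CC)CC)CC#C[Si](C(C)C)(C(C)C)C(C)C | intermediate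
21 | (1RS,2S)-1-[(3R)-6-methyl-3-(prop-1-en-2-yl)cyclohexa-1,5-dien-1-yl]-5-[tri(propan-2-yl)silyl]pent-4-yne-1,2-diol | C=C(C)[C@@H]1CC=C(C)C(=C1)C(O)[C@@H](O)CC#C[Si](C(C)C)(C(C)C)C(C)C | intermediate
22 | dienyl dioxolane: (5S)-2-[(2Z)-5-[(tert-butyldiphenylsilyl)oxy]pent-2-en-2-yl]-4-[(3R)-6-methyl-3-(prop-1-en-2-yl)cyclohexa-1,5-dien-1-yl]-5-{3-[tri(propan-2-yl)silyl]prop-2-yn-1-yl}-1,3-dioxolane, mixture at C2 and C4 of the dioxolane | C=C(C)[C@@H]1CC=C(C)C(=C1)C2OC(/C(C)=C\CCO[Si](c3ccccc3)(c3ccccc3)C(C)(C)C)O[C@H]2CC#C[Si](C(C)C)(C(C)C)C(C)C | intermediate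
23 | oxocarbenium ion on the C9 oxygen with the carbinol oxygen bound to SnCl4 (zwitterion, not isolated) | C=C(C)[C@@H]1CC=C(C)C(=C1)C(O[Sn-](Cl)(Cl)(Cl)Cl)[C@H](CC#C[Si](C(C)C)(C(C)C)C(C)C)[O+]=C/C(C)=C\CCO[Si](c2ccccc2)(c2ccccc2)C(C)(C)C | intermediate
24 | C10 allyl cation in the six-membered oxacycle O–C2–C1–C10–C(carbinol)–C9, carbinol oxygen bound to SnCl4 (zwitterion, not isolated) | C=C(C)[C@@H]1CC=C(C)[C+]2[C@H]1[C@@H](/C(C)=C\CCO[Si](c3ccccc3)(c3ccccc3)C(C)(C)C)O[C@@H](CC#C[Si](C(C)C)(C(C)C)C(C)C)C2O[Sn-](Cl)(Cl)(Cl)Cl | intermediate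
25 | C10-formyl cis-hexahydroisobenzofuran: 1-[(2Z)-5-[(tert-butyldiphenylsilyl)oxy]pent-2-en-2-yl]-4-methyl-7-(prop-1-en-2-yl)-3-{3-[tri(propan-2-yl)silyl]prop-2-yn-1-yl}-1,3,3a,6,7,7a-hexahydro-2-benzofuran-3a-carbaldehyde; C1, C2, C9, C14 configured as in the target, formyl in the place of H10 (formyl, H1, C2 alkenyl and C9 propargyl on one face of the tetrahydrofuran) | C=C(C)[C@@H]1CC=C(C)[C@]2(C=O)[C@H]1[C@@H](/C(C)=C\CCO[Si](c3ccccc3)(c3ccccc3)C(C)(C)C)O[C@H]2CC#C[Si](C(C)C)(C(C)C)C(C)C | intermediate
26 | decarbonylated cis-hexahydroisobenzofuran (H10 cis to H1; C11=C12, C14 isopropenyl, (Z)-C3=C4, C6 silyl ether, silyl-capped alkyne) | C=C(C)[C@@H]1CC=C(C)[C@@H]2[C@H]1[C@@H](/C(C)=C\CCO[Si](c3ccccc3)(c3ccccc3)C(C)(C)C)O[C@H]2CC#C[Si](C(C)C)(C(C)C)C(C)C | intermediate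
27 | C6 homoallylic alcohol of 26 (silyl ether removed) | C=C(C)[C@@H]1CC=C(C)[C@@H]2[C@H]1[C@@H](/C(C)=C\CCO)O[C@H]2CC#C[Si](C(C)C)(C(C)C)C(C)C | intermediate
28 | (3S,4S)-3,4-epoxide of 27 (cis-epoxide, oxygen on the face flanked by the ring oxygen) | C=C(C)[C@@H]1CC=C(C)[C@@H]2[C@H]1[C@@H]([C@@]3(C)O[C@H]3CCO)O[C@H]2CC#C[Si](C(C)C)(C(C)C)C(C)C | intermediate
29 | C3,C6-diol: (3S) tertiary alcohol, C4–C6 chain ending in CH2OH | C=C(C)[C@@H]1CC=C(C)[C@@H]2[C@H]1[C@@H]([C@@](C)(O)CCCO)O[C@H]2CC#C[Si](C(C)C)(C(C)C)C(C)C | intermediate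
30 | C6 tert-butyldiphenylsilyl ether of 29 | C=C(C)[C@@H]1CC=C(C)[C@@H]2[C@H]1[C@@H]([C@@](C)(O)CCCO[Si](c3ccccc3)(c3ccccc3)C(C)(C)C)O[C@H]2CC#C[Si](C(C)C)(C(C)C)C(C)C | intermediate
31 | B-(C16-alkyl)-9-borabicyclo[3.3.1]nonane from 30 (not isolated) | B1(C[C@H](C)[C@@H]2CC=C(C)[C@@H]3[C@H]2[C@@H]([C@@](C)(O)CCCO[Si](c4ccccc4)(c4ccccc4)C(C)(C)C)O[C@H]3CC#C[Si](C(C)C)(C(C)C)C(C)C)C5CCCC1CCC5 | intermediate
32 | (15R) C16 primary alcohol with free (3S) tertiary hydroxyl | OC[C@H](C)[C@@H]1CC=C(C)[C@@H]2[C@H]1[C@@H]([C@@](C)(O)CCCO[Si](c3ccccc3)(c3ccccc3)C(C)(C)C)O[C@H]2CC#C[Si](C(C)C)(C(C)C)C(C)C | intermediate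
33 | C16 trifluoromethanesulfonate of 32 (not isolated) | O=S(=O)(OC[C@H](C)[C@@H]1CC=C(C)[C@@H]2[C@H]1[C@@H]([C@@](C)(O)CCCO[Si](c3ccccc3)(c3ccccc3)C(C)(C)C)O[C@H]2CC#C[Si](C(C)C)(C(C)C)C(C)C)C(F)(F)F | intermediate
34 | oxepane tricycle (C3–O–C16 ether; C11=C12; C6 silyl ether; silyl-capped alkyne on C8) | CC(C)(C)[Si](c1ccccc1)(c1ccccc1)OCCC[C@]2(C)OC[C@H](C)[C@@H]3CC=C(C)[C@@H]4[C@H]3[C@@H]2O[C@H]4CC#C[Si](C(C)C)(C(C)C)C(C)C | intermediate
35 | (11R,12S)-cis-diol of 34 (both hydroxyls on the face opposite the tetrahydrofuran) | CC(C)(C)[Si](c1ccccc1)(c1ccccc1)OCCC[C@]2(C)OC[C@H](C)[C@@H]3C[C@H](O)[C@](C)(O)[C@@H]4[C@H]3[C@@H]2O[C@H]4CC#C[Si](C(C)C)(C(C)C)C(C)C | intermediate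
36 | octanoyl chloride | CCCCCCCC(=O)Cl | starting material
37 | C12 octanoate of 35 (C11 hydroxyl free) | CC(C)(C)[Si](c1ccccc1)(c1ccccc1)OCCC[C@]2(C)OC[C@H](C)[C@@H]3C[C@H](OC(=O)CCCCCCC)[C@](C)(O)[C@@H]4[C@H]3[C@@H]2O[C@H]4CC#C[Si](C(C)C)(C(C)C)C(C)C | intermediate
38 | desilylated octanoate: C6 primary alcohol, terminal alkyne on C8 | OCCC[C@]2(C)OC[C@H](C)[C@@H]3C[C@H](OC(=O)CCCCCCC)[C@](C)(O)[C@@H]4[C@H]3[C@@H]2O[C@H]4CC#C | intermediate
39 | (Z)-2-iodoalkenyl-9-borabicyclo[3.3.1]nonane from 38 (boron on C19, iodine on C7; not isolated) | OCCC[C@]2(C)OC[C@H](C)[C@@H]3C[C@H](OC(=O)CCCCCCC)[C@](C)(O)[C@@H]4[C@H]3[C@@H]2O[C@H]4C/C(I)=C/B5C6CCCC5CCC6 | intermediate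
40 | 2-iodoallyl compound (C7 iodide, C19 methylene, C6 primary alcohol) | OCCC[C@]2(C)OC[C@H](C)[C@@H]3C[C@H](OC(=O)CCCCCCC)[C@](C)(O)[C@@H]4[C@H]3[C@@H]2O[C@H]4CC(I)=C | intermediate
41 | C6 aldehyde of 40 | O=CCC[C@]2(C)OC[C@H](C)[C@@H]3C[C@H](OC(=O)CCCCCCC)[C@](C)(O)[C@@H]4[C@H]3[C@@H]2O[C@H]4CC(I)=C | intermediate
42 | tetracyclic C6 allylic alcohol (oxonane closed, C7=C19 methylene; C6 configuration not specified) | C=C1C(O)CC[C@]2(C)OC[C@H](C)[C@@H]3C[C@H](OC(=O)CCCCCCC)[C@](C)(O)[C@@H]4[C@H]3[C@@H]2O[C@H]4C1 | intermediate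
43 | C6 methyl carbonate of 42 | C=C1C(OC(=O)OC)CC[C@]2(C)OC[C@H](C)[C@@H]3C[C@H](OC(=O)CCCCCCC)[C@](C)(O)[C@@H]4[C@H]3[C@@H]2O[C@H]4C1 | intermediate
44 | CNP0286133.1, (1S,2S,3S,9S,10R,11R,12S,14S,15R) in the overview numbering | C=C1CCC[C@]2(C)OC[C@H](C)[C@@H]3C[C@H](OC(=O)CCCCCCC)[C@](C)(O)[C@@H]4[C@H]3[C@@H]2O[C@H]4C1 | target

**Step count and risks**

Total step count: 29. Longest linear sequence: 23 steps (steps 6–9 and 11–29, from (R)-glycidol).

Steps most likely to fail:

Step 14. The Lewis acid may ionize the acetal unproductively before the Prins step can occur: cleavage toward the dienylic carbon with loss of the diene to cationic side reactions, or Z to E scrambling of the alkenyl oxocarbenium ion. The fallback sets out from 20 and comes back at 25. The carbinol hydroxyl of 20 is silylated (i-Pr3SiOTf, 2,6-lutidine) to give bis-silyl ether F1. The triethylsilyl group is then removed selectively (HF·pyridine, 0 °C) to give C9 alcohol F2. F2 is condensed with enal 8 under BF3·OEt2 at low temperature. The oxocarbenium ion can then form only on the C9 oxygen, and the silyloxy group terminates the cascade as in the Prins–pinacol reactions of allylic silyl ethers, giving 25 directly.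

Step 17. Oxygen delivery to C3=C4 may show poor facial selectivity, so that the epoxide of the other face forms beside or instead of 28. The fallback sets out from 27 and comes back at 34; it uses that epoxide with inversion at C3 instead of discarding it. The (3R,4R)-epoxy alcohol F3 is silylated at the C6 hydroxyl (t-BuPh2SiCl, imidazole) to give silyl ether F4. Hydroboration–oxidation of the isopropenyl group (9-BBN; then NaOH, H2O2) gives C16 alcohol F5. Acid-catalysed (camphorsulfonic acid, CH2Cl2) opening of the epoxide by the C16 hydroxyl at the tertiary C3, with inversion, closes the oxepane and gives C4 alcohol F6. Barton–McCombie deoxygenation through xanthate F7 (NaH, CS2, MeI; then Bu3SnH, AIBN, toluene, 80 °C) removes the C4 hydroxyl and gives 34.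

Step 29. Regiocontrol in the hydride transfer within the π-allyl complex may be lost (hydride to C19, or β-hydride elimination), which would give the endocyclic alkene or a diene. The fallback sets out from 42 and comes back at 44. A rhenium-catalysed 1,3-transposition of the allylic alcohol (Ph3SiOReO3, Et2O) gives primary allylic alcohol F8. A Mitsunobu reaction of F8 with 2-nitrobenzenesulfonylhydrazide (Ph3P, diethyl azodicarboxylate, THF, −30 °C → rt) follows. The allylic diazene F9 that results loses N2 in a retro-ene shift that places hydrogen on C6 and the alkene at C7=C19.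

**Further compounds**

F1 | step 14 | carbinol triisopropylsilyl ether of 20 (C9 triethylsilyl ether retained) | C=C(C)[C@@H]1CC=C(C)C(=C1)C(O[Si](C(C)C)(C(C)C)C(C)C)[C@@H](O[Si](CC)(CC)CC)CC#C[Si](C(C)C)(C(C)C)C(C)C
F2 | step 14 | C9 alcohol with carbinol triisopropylsilyl ether | C=C(C)[C@@H]1CC=C(C)C(=C1)C(O[Si](C(C)C)(C(C)C)C(C)C)[C@@H](O)CC#C[Si](C(C)C)(C(C)C)C(C)C
F3 | step 17 | (3R,4R)-epoxy alcohol, the 3,4-bis-epimer of 28 | C=C(C)[C@@H]1CC=C(C)[C@@H]2[C@H]1[C@@H]([C@]3(C)O[C@@H]3CCO)O[C@H]2CC#C[Si](C(C)C)(C(C)C)C(C)C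
F4 | step 17 | C6 tert-butyldiphenylsilyl ether of F3 | C=C(C)[C@@H]1CC=C(C)[C@@H]2[C@H]1[C@@H]([C@]3(C)O[C@@H]3CCO[Si](c4ccccc4)(c4ccccc4)C(C)(C)C)O[C@H]2CC#C[Si](C(C)C)(C(C)C)C(C)C
F5 | step 17 | (15R) C16 primary alcohol of F4 | OC[C@H](C)[C@@H]1CC=C(C)[C@@H]2[C@H]1[C@@H]([C@]3(C)O[C@@H]3CCO[Si](c4ccccc4)(c4ccccc4)C(C)(C)C)O[C@H]2CC#C[Si](C(C)C)(C(C)C)C(C)C
F6 | step 17 | oxepane with C4 secondary hydroxyl (C3 configured as in 34) | CC(C)(C)[Si](c1ccccc1)(c1ccccc1)OCC[C@@H](O)[C@]2(C)OC[C@H](C)[C@@H]3CC=C(C)[C@@H]4[C@H]3[C@@H]2O[C@H]4CC#C[Si](C(C)C)(C(C)C)C(C)C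
F7 | step 17 | C4 O-(S-methyl dithiocarbonate) of F6 | CC(C)(C)[Si](c1ccccc1)(c1ccccc1)OCC[C@@H](OC(=S)SC)[C@]2(C)OC[C@H](C)[C@@H]3CC=C(C)[C@@H]4[C@H]3[C@@H]2O[C@H]4CC#C[Si](C(C)C)(C(C)C)C(C)C
F8 | step 29 | C19 primary allylic alcohol with endocyclic C6=C7 alkene | OCC1=CCC[C@]2(C)OC[C@H](C)[C@@H]3C[C@H](OC(=O)CCCCCCC)[C@](C)(O)[C@@H]4[C@H]3[C@@H]2O[C@H]4C1
F9 | step 29 | C19 allylic diazene from F8 (not isolated) | N=NCC1=CCC[C@]2(C)OC[C@H](C)[C@@H]3C[C@H](OC(=O)CCCCCCC)[C@](C)(O)[C@@H]4[C@H]3[C@@H]2O[C@H]4C1
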